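**Plan**

1. Cuts: ring C is opened at O1–C2 and its C4–C3 bond is traced back to a C4a aldehyde plus a phenylacetylide, leaving 3-(2-hydroxy-6-methoxyphenyl)-5,5-dimethylbutenolide. Ring A of this phenol is then cut at C8–C8a, C6–C7 and C4a–C8a into cyclobutenone (C8a, C6, C5, C4a) and a methoxyalkyne (C7, C8) that already carries the butenolide. The alkyne is cut at its bond to butenolide C3.
2. Enabling feature: ring A has oxygen on C8a, the butenolide on C8 and methoxy on C7 in an unbroken row, with C5 and C6 unsubstituted. This is the hydroxyl / alkyne substituent / alkoxy pattern written by a cyclobutenone–alkoxyalkyne benzannulation.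
3. Forward order: butenolide ring by lactonisation, then alpha-bromination and Negishi alkynylation, then ring A by benzannulation, then ortho-formylation at C4a, then alkynylation, oxidation and 6-endo closure of ring C.
4. Stereochemistry: the target has no stereocentre. The transient centres (dibromide, vinylcyclobutenone, carbinol) are racemic and are erased.

Key step: step 7

Remark: the bond between C8 and the butenolide is assumed to rotate freely at room temperature, so the target is treated as achiral, as its SMILES indicates.

**Route**

Step 1
Reactants: 1 2-methylbut-3-yn-2-ol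
Product: 3 4-hydroxy-4-methylpent-2-ynoic acid, via dilithio alkynolate 2 (not isolated)
Conditions: n-BuLi (2.1 equiv), THF, −78 to 0 °C; CO2, −78 °C to rt; aq. HCl
Reagents that add atoms: carbon dioxide, O=C=O
Why: Double deprotonation gives the O,C-dilithio species, whose acetylide carbon is carboxylated by CO2 (acetylide carboxylation), the standard entry to 4-hydroxy-2-alkynoic acids.

Step 2
Reactants: 3 4-hydroxy-4-methylpent-2-ynoic acid
Product: 5 5,5-dimethylfuran-2(5H)-one, via cis-hydroxy acid 4 (not isolated)
Conditions: H2 (1 atm), Pd/CaCO3 poisoned with Pb(OAc)2, quinoline, EtOAc, rt; then TsOH (cat.), CH2Cl2, rt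
Reagents that add atoms: none
Why: Lindlar semihydrogenation gives the Z-alkene, which holds the tertiary hydroxyl and the carboxyl on the same side, so lactonisation to the butenolide follows readily and is helped by the gem-dimethyl group.

Step 3
Reactants: 5 5,5-dimethylfuran-2(5H)-one
Product: 7 3-bromo-5,5-dimethylfuran-2(5H)-one, via trans-dibromolactone 6 (not isolated)
Conditions: Br2, CH2Cl2, 0 to 40 °C; then Et3N, 0 °C
Reagents that add atoms: bromine, BrBr
Why: Anti addition of bromine followed by E1cB loss of HBr (the acidic C3–H is removed and the C4 bromide leaves) is the usual bromination–dehydrobromination route to alpha-bromobutenolides, and the absence of a gamma-hydrogen excludes other eliminations.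

Step 4
Reactants: 7 3-bromo-5,5-dimethylfuran-2(5H)-one and 8 chloroacetaldehyde dimethyl acetal
Product: 11 3-(methoxyethynyl)-5,5-dimethylfuran-2(5H)-one, via lithium methoxyacetylide 9 (not isolated), via methoxyethynylzinc chloride 10 (not isolated)
Conditions: 8 (1.5 equiv), LiNEt2 (3 equiv per 8, from Et2NH and n-BuLi), THF, 0 °C; ZnCl2, 0 °C; then 7, Pd(PPh3)4 (5 mol %), THF, 0 °C to rt; chromatography on Et3N-deactivated silica
Reagents that add atoms: none
Why: Two eliminations and a deprotonation by the amide base turn the chloroacetal into the alkoxyacetylide, which after transmetalation to zinc couples with the electron-poor alkenyl bromide under zerovalent palladium catalysis (Negishi alkynylation) under conditions mild enough for the lactone and the acid-sensitive ynol ether.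

Step 5
Reactants: 12 3-oxocyclobutanecarboxylic acid
Product: 13 3-bromocyclobutanone
Conditions: HgO, Br2, MgSO4, CH2Cl2, reflux
Reagents that add atoms: bromine, BrBr
Why: Bromodecarboxylation of the acid through its acyl hypobromite (Hunsdiecker reaction in the Cristol–Firth variant) is the established preparation of this bromoketone.

Step 6
Reactants: 13 3-bromocyclobutanone
Product: 14 cyclobut-2-en-1-one
Conditions: n-Bu3N, rt, reduced pressure, product collected in a −78 °C trap and kept as a cold toluene solution
Reagents that add atoms: none
Why: E1cB dehydrobromination by a high-boiling, non-nucleophilic amine allows the volatile, polymerisation-prone enone to be distilled out of the base as it forms.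

Step 7
Reactants: 11 3-(methoxyethynyl)-5,5-dimethylfuran-2(5H)-one and 14 cyclobut-2-en-1-one
Product: 19 3-(2-hydroxy-6-methoxyphenyl)-5,5-dimethylfuran-2(5H)-one, via vinylketene 15 (not isolated), via vinylcyclobutenone 16 (not isolated), via dienylketene 17 (not isolated), via cyclohexadienone 18 (not isolated)
Conditions: 14 (1.5 equiv), toluene, 80 °C then 110 °C, sealed tube; crude stirred briefly in K2CO3/MeOH, 0 °C, to cleave any O-acylated phenol
Reagents that add atoms: none
Why: On heating, cyclobutenone 14 opens reversibly by a 4π-electrocyclic reaction to vinylketene 15, whose electrophilic carbonyl carbon is attacked by the nucleophilic, butenolide-bearing carbon of ynol ether 11 in a regioselective ketene–alkyne (2+2) cycloaddition that forms C8–C8a and C6–C7 and gives 4-vinylcyclobutenone 16. A second 4π-opening gives dienylketene 17, and ring A closes by a thermally allowed disrotatory 6π-electrocyclisation between the ketene carbon and the vinyl terminus (C4a–C8a) to cyclohexadienone 18, which tautomerises irreversibly to phenol 19; this is the Danheiser benzannulation of cyclobutenones with alkoxyalkynes. The only stereocentre that appears, the vinyl-bearing carbon of 16, is racemic and is lost on ring opening, so no stereocontrol is required. The selectivity needed is the orientation of the alkyne, and the methoxy group secures it by polarising the triple bond so that the distal, butenolide-bearing carbon bonds to the ketene carbonyl and ends between the hydroxyl and methoxy carbons; the butenolide is attached through the carbon alpha to its carbonyl, so it is only cross-conjugated and does not reverse this polarisation. Chemoselectivity rests on the ketene preferring the electron-rich alkyne over the electron-poor trisubstituted butenolide alkene, and the gem-dimethyl group leaves no gamma-hydrogen for enolisation. Aromatisation drives the cascade, and the congested aryl–butenolide bond is made while it is still an unhindered alkynyl–alkenyl bond.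

Step 8
Reactants: 19 3-(2-hydroxy-6-methoxyphenyl)-5,5-dimethylfuran-2(5H)-one
Product: 21 3-(5,5-dimethyl-2-oxo-2,5-dihydrofuran-3-yl)-2-hydroxy-4-methoxybenzaldehyde, via salicyl alcohol 20 (not isolated)
Conditions: MgCl2, Et3N, (CH2O)n, MeCN, reflux; 1 M HCl
Reagents that add atoms: paraformaldehyde (as formaldehyde), C=O
Why: The magnesium phenoxide delivers coordinated formaldehyde only to the one free ortho carbon, which is also para to the methoxy group, and the resulting salicyl alcohol 20 is oxidised in the flask by a second formaldehyde through an Oppenauer-type hydride transfer (ortho-specific Casnati–Skattebøl formylation), conditions that leave the butenolide untouched.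

Step 9
Reactants: 21 3-(5,5-dimethyl-2-oxo-2,5-dihydrofuran-3-yl)-2-hydroxy-4-methoxybenzaldehyde and 22 phenylethynylmagnesium bromide (commercial THF solution)
Product: 23 3-[2-hydroxy-3-(1-hydroxy-3-phenylprop-2-yn-1-yl)-6-methoxyphenyl]-5,5-dimethylfuran-2(5H)-one (racemic)
Conditions: 22 (3 equiv), THF, −20 to 0 °C; sat. aq. NH4Cl
Reagents that add atoms: none
Why: The first equivalent of the alkynyl Grignard reagent forms the magnesium phenoxide, whose chelate activates the aldehyde for 1,2-addition of the second (Grignard alkynylation), while the conjugated lactone carbonyl, shielded by the twisted aryl group, should not react at or below 0 °C; the new carbinol centre is racemic and is removed in step 10.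

Step 10
Reactants: 23 3-[2-hydroxy-3-(1-hydroxy-3-phenylprop-2-yn-1-yl)-6-methoxyphenyl]-5,5-dimethylfuran-2(5H)-one
Product: 26 8-(5,5-dimethyl-2-oxo-2,5-dihydrofuran-3-yl)-7-methoxy-2-phenyl-4H-chromen-4-one, via ynone 24 (not isolated), via enaminone 25 (not isolated)
Conditions: MnO2 (activated, excess), CH2Cl2, rt; filter; Et2NH, EtOH, rt to 60 °C
Reagents that add atoms: none
Why: MnO2 oxidises the benzylic–propargylic alcohol selectively to ynone 24, diethylamine then adds to it (aza-Michael) to give enaminone 25, and the phenol displaces the amine by 6-endo addition–elimination, which closes ring C as the pyranone and avoids the 5-exo aurone (amine-mediated cyclisation of o-hydroxyaryl ynones to flavones).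

**Compound list**

1 | 2-methylbut-3-yn-2-ol | CC(C)(O)C#C | starting material
2 | lithium 4-lithio-2-methylbut-3-yn-2-olate | [Li]C#CC(C)(C)O[Li] | intermediate (not isolated)
3 | 4-hydroxy-4-methylpent-2-ynoic acid | CC(C)(O)C#CC(=O)O | intermediate
4 | (Z)-4-hydroxy-4-methylpent-2-enoic acid | CC(C)(O)/C=C\C(=O)O | intermediate (not isolated)
5 | 5,5-dimethylfuran-2(5H)-one | CC1(C)C=CC(=O)O1 | intermediate
6 | trans-3,4-dibromo-5,5-dimethyldihydrofuran-2(3H)-one (racemic, one enantiomer drawn) | O=C1OC(C)(C)[C@@H](Br)[C@@H]1Br | intermediate (not isolated)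
7 | 3-bromo-5,5-dimethylfuran-2(5H)-one | CC1(C)C=C(Br)C(=O)O1 | intermediate
8 | chloroacetaldehyde dimethyl acetal (2-chloro-1,1-dimethoxyethane) | COC(CCl)OC | starting material
9 | lithium methoxyacetylide | [Li]C#COC | intermediate (not isolated)
10 | (methoxyethynyl)zinc chloride | Cl[Zn]C#COC | intermediate (not isolated)
11 | 3-(methoxyethynyl)-5,5-dimethylfuran-2(5H)-one | COC#CC1=CC(C)(C)OC1=O | intermediate
12 | 3-oxocyclobutanecarboxylic acid | O=C1CC(C(=O)O)C1 | starting material
13 | 3-bromocyclobutanone | O=C1CC(Br)C1 | intermediate
14 | cyclobut-2-en-1-one | O=C1CC=C1 | intermediate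
15 | buta-1,3-dien-1-one (vinylketene) | C=CC=C=O | intermediate (not isolated)
16 | 3-(3-ethenyl-2-methoxy-4-oxocyclobut-1-en-1-yl)-5,5-dimethylfuran-2(5H)-one (racemic) | O=C1C(C2=CC(C)(C)OC2=O)=C(OC)C1C=C | intermediate (not isolated)
17 | 3-[(3E)-3-methoxy-1-oxohexa-1,3,5-trien-2-yl]-5,5-dimethylfuran-2(5H)-one | O=C=C(C1=CC(C)(C)OC1=O)/C(OC)=C\C=C | intermediate (not isolated)
18 | 3-(2-methoxy-6-oxocyclohexa-1,3-dien-1-yl)-5,5-dimethylfuran-2(5H)-one | O=C1CC=CC(OC)=C1C1=CC(C)(C)OC1=O | intermediate (not isolated)
19 | 3-(2-hydroxy-6-methoxyphenyl)-5,5-dimethylfuran-2(5H)-one | COc1cccc(O)c1C1=CC(C)(C)OC1=O | intermediate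
20 | 3-[2-hydroxy-3-(hydroxymethyl)-6-methoxyphenyl]-5,5-dimethylfuran-2(5H)-one | COc1ccc(CO)c(O)c1C1=CC(C)(C)OC1=O | intermediate (not isolated)
21 | 3-(5,5-dimethyl-2-oxo-2,5-dihydrofuran-3-yl)-2-hydroxy-4-methoxybenzaldehyde | COc1ccc(C=O)c(O)c1C1=CC(C)(C)OC1=O | intermediate
22 | phenylethynylmagnesium bromide | Br[Mg]C#Cc1ccccc1 | starting material
23 | 3-[2-hydroxy-3-(1-hydroxy-3-phenylprop-2-yn-1-yl)-6-methoxyphenyl]-5,5-dimethylfuran-2(5H)-one (racemic) | COc1ccc(C(O)C#Cc2ccccc2)c(O)c1C1=CC(C)(C)OC1=O | intermediate
24 | 3-[2-hydroxy-6-methoxy-3-(3-phenylprop-2-ynoyl)phenyl]-5,5-dimethylfuran-2(5H)-one | COc1ccc(C(=O)C#Cc2ccccc2)c(O)c1C1=CC(C)(C)OC1=O | intermediate (not isolated)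
25 | 3-{3-[(E)-3-(diethylamino)-3-phenylprop-2-enoyl]-2-hydroxy-6-methoxyphenyl}-5,5-dimethylfuran-2(5H)-one | CCN(CC)/C(=C/C(=O)c1ccc(OC)c(C2=CC(C)(C)OC2=O)c1O)c1ccccc1 | intermediate (not isolated)
26 | 8-(5,5-dimethyl-2-oxo-2,5-dihydrofuran-3-yl)-7-methoxy-2-phenyl-4H-chromen-4-one | COc1ccc2c(=O)cc(-c3ccccc3)oc2c1C1=CC(C)(C)OC1=O | target

**Count**

Total steps: 10. Longest linear sequence: 8 (steps 1, 2, 3, 4, 7, 8, 9, 10). The cyclobutenone branch (steps 5 and 6) joins at step 7.

**Steps most likely to fail**

1. Step 7. Oligomerisation of cyclobutenone and of the vinylketene may outrun the ketene–alkyne addition, because the alkenyl-conjugated ynol ether is a weaker nucleophile than an alkyl-substituted one. The ynol ether may also decompose on prolonged heating before it is consumed. The fallback gives up the benzannulation for a cross-coupling; it sets out from 7 and returns at 19. 3-Methoxyphenol is protected with MOMCl and i-Pr2NEt to give 1-methoxy-3-(methoxymethoxy)benzene F1. Lithiation between the two oxygens (n-BuLi, THF, 0 °C), trapping with B(Oi-Pr)3 and mild acidic work-up give [2-methoxy-6-(methoxymethoxy)phenyl]boronic acid F2. Suzuki–Miyaura coupling of F2 with 7 (Pd(OAc)2, SPhos, K3PO4, toluene/water, 80 °C) should give 3-[2-methoxy-6-(methoxymethoxy)phenyl]-5,5-dimethylfuran-2(5H)-one F3. HCl in MeOH removes the MOM group and delivers 19.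

2. Step 4. Diethylamine and lithium methoxide carried over from the acetylide generation may attack the bromobutenolide, and the ynol ether may hydrate during isolation. The fallback replaces the one-pot zinc reagent by an isolated, salt-free tin reagent; it sets out from 8 (through 9) and 7 and returns at 11. Acetylide 9 is quenched with Bu3SnCl and the product distilled to give tributyl(methoxyethynyl)stannane F4. Stille coupling of F4 with 7 (Pd(PPh3)4, toluene, 60 °C) under neutral conditions should give 11.

3. Step 9. The alkynyl Grignard reagent may add to the lactone carbonyl, or addition to the chelated phenoxide aldehyde may stall. The fallback avoids carbon nucleophiles altogether; it sets out from 19, bypasses steps 8 to 10 and returns at 26. Iodination of 19 with N-iodosuccinimide (MeCN, 0 °C) is expected to occur ortho to the hydroxyl and para to the methoxy group, because the other activated site is screened by the methoxy methyl that the butenolide turns toward it. This would give 3-(2-hydroxy-3-iodo-6-methoxyphenyl)-5,5-dimethylfuran-2(5H)-one F5. Carbonylative Sonogashira annulation of F5 with phenylacetylene (CO 1 atm, PdCl2(PPh3)2, Et2NH, 60–100 °C) passes through ynone 24 and enaminone 25 in the flask and should give 26 directly.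

**Further compounds**

F1 | step 7 | 1-methoxy-3-(methoxymethoxy)benzene | COCOc1cccc(OC)c1
F2 | step 7 | [2-methoxy-6-(methoxymethoxy)phenyl]boronic acid | COCOc1cccc(OC)c1B(O)O
F3 | step 7 | 3-[2-methoxy-6-(methoxymethoxy)phenyl]-5,5-dimethylfuran-2(5H)-one | COCOc1cccc(OC)c1C1=CC(C)(C)OC1=O
F4 | step 4 | tributyl(methoxyethynyl)stannane | CCCC[Sn](CCCC)(CCCC)C#COC
F5 | step 9 | 3-(2-hydroxy-3-iodo-6-methoxyphenyl)-5,5-dimethylfuran-2(5H)-one | COc1ccc(I)c(O)c1C1=CC(C)(C)OC1=O
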